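(The readings are calculated for substances that don't exist.)

The constants of this flask are not given, so they must be read from two runs with the same partner charge: gamma, the flask itself followed so far, and delta, which carries 0.680 of gamma's substrate.

| setting | gamma | delta | flask |
|---|---|---|---|
| left-handed substrate | 0.50 M | 0.34 M | 0.50 M |
| right-handed substrate | 0.50 M | 0.34 M | 0.50 M |
| partner | 1.1 M | 1.1 M | 1.10 M |
| racemization catalyst | 1 mM | 1 mM | 1.0 mM |
| impurity | 0.99 mM | 0.99 mM | 0.99 mM |
| temperature | 25 °C | 25 °C | 25 °C |
| remark | the very flask that is asked about, followed so far | run made earlier |  |
| time |  |  | 2.5 d |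

| run | time / h | left-handed product / % | left-handed substrate / % |
|---|---|---|---|
| gamma | 8.00 | 10.2 | 39.4 |
| gamma | 15.0 | 12.1 | 38.7 |
| gamma | 25.0 | 13.2 | 36.8 |
| gamma | 30.0 | 13.7 | 37.1 |
| gamma | 40.0 | 12.4 | 37.3 |
| gamma | 50.0 | 12.9 | 37.1 |
| delta | 0.833 | 2.6 | 48.5 |
| delta | 2.50 | 5.2 | 45.5 |
| delta | 4.00 | 7.4 | 44.0 |
| delta | 6.00 | 9.3 | 40.8 |
| delta | 10.0 | 11.5 | 38.2 |
| delta | 12.0 | 12.2 | 37.4 |

(readings scatter by 0.5 percentage points)

- partner is single-handed; left-handed substrate and right-handed substrate are mirror images of each other, charged as a racemate, each of them at the stated concentration
- what is taken out of left-handed product is counted as made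
- additions bring no volume worth counting
- the earlier runs do not show what temperature does; that part of a forecast is a guess
- the handed part of partner does not stay in what it makes, so the products of the two hands are mirror images too

- elm: at 2.5 d take out 90 % of the left-handed product then present, then wait 30 h
- oak: at 2.5 d raise the temperature by 15 K, then wait 30 h
- cedar: at 2.5 d add partner, 50.0 % of the amount charged, then wait 30 h
- alder: change nothing and wait 30 h more
- maple: at 2.5 d add racemization catalyst, 100 % of the amount charged, then wait 30 h

1. left-handed product, in percent of the left-handed substrate and right-handed substrate together first charged, at 2.5 d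
2. the option that brings most further left-handed product ("none" if no option brings more than 2 percentage points) (elm / oak / cedar / alder / maple / none)
3. left-handed product present, with what was taken out counted in, in percent of the left-handed substrate and right-handed substrate together first charged, after elm
4. left-handed product present, with what was taken out counted in, in percent of the left-handed substrate and right-handed substrate together first charged, after maple

Read in fractions of the charge, the last rows of gamma stand still. From 25.0 h on, gamma's left-handed substrate averages 37.1 % of the two substrates together. So 74.2 % of the left-handed substrate charged survives in gamma.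

Now follow one molecule of it. It runs a pseudo-first-order risk of meeting partner, and its chance of surviving is the exponential of minus its expected hits. That gives 0.299 for gamma, the hit number: minus the logarithm of the surviving fraction, or the hits one charge of partner deals to each left-handed substrate molecule before the stall.

The last row of delta gives the next thought. Its left-handed substrate reads 37.4 % at 12.0 h, which is 0.290 hits, close to gamma's reading, with less substrate in delta. So, with the partner charge held, the hit number reads the same within the scatter at either substrate charge, though delta is not followed past 12.0 h.

A stall with 74.2 % of the left-handed substrate standing in gamma can be a balance or a partner that dies by itself, and these two runs do not part them. My own reckoning takes the dying partner, as a judgement. Left-handed product in the flask then stays near 12.9 %. Elm, alder and maple bring no partner, so no hits, and oak is a guess. Cedar's 50.0 % deals 0.150 hits to the 37.1 % standing, which makes 5.1 percentage points more, above the margin.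

The forecast reads the stall otherwise: “This looks like a reversible equilibrium”. It gives 13.1 %, names elm, and puts elm at 21 % and maple at 14.6 %.

    partner + left-handed substrate → left-handed product (k = 1.40 × 10⁻⁵ M⁻¹ s⁻¹, Ea = 90.0 kJ mol⁻¹)
    partner + right-handed substrate → right-handed product (k = 8.40 × 10⁻⁶ M⁻¹ s⁻¹, Ea = 66.0 kJ mol⁻¹)
    left-handed substrate + racemization catalyst ⇌ right-handed substrate + racemization catalyst, rate k3*[racemization catalyst]*[left-handed substrate] forward; the back reaction follows from the equilibrium constant (k = 0.0470 M⁻¹ s⁻¹, Ea = 49.0 kJ mol⁻¹)
    racemization catalyst + impurity → spent catalyst A (k = 3.70 M⁻¹ s⁻¹, Ea = 56.0 kJ mol⁻¹)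
    partner → decomposed reagent (k = 4.10 × 10⁻⁵ s⁻¹, Ea = 95.0 kJ mol⁻¹)
    partner + racemization catalyst → spent catalyst B (k = 9.30 × 10⁻⁶ M⁻¹ s⁻¹, Ea = 85.0 kJ mol⁻¹)
    (constants at 25 °C)

The flask gives 13.1 %, and the best option is cedar, with 5.4 points more against the 5.1 points reckoned. Elm ends at 13.1 % and maple at 13.1 %. At 60.0 h free partner stands at 0 % of its charge, with 0.886 M of decomposed reagent. A neighbour flask with 2.8 M of partner reckons, in proportion to its partner charge, to 0.761 hits, so its left-handed product reckons to 26.6 %. That neighbour flask gives 27.5 %.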